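**Plan**

1. Numbering: chroman numbering for the core (O1, C2, C3, C4, C4a, C5 to C8, C8a; ring A = carbocycle, ring B = pyranone), C1' to C8' for the octanoic acid chain, ring D = cyclobutane. The retrosynthesis cuts C8–prenyl, then C8–CH2 (ring D), then O1–C2 and C4–C4a (ring B), and last C6–C3', which leaves phloroglucinol and (E)-oct-2-enal.
2. Enabling feature: C6 lies between O5 and O7 on ring A, a phloroglucinol ring. In phloroglucinol the three ring CH are homotopic and each has two ortho OH, so the C6–C3' bond is made first, by asymmetric conjugate addition to the enal, with no regiochemical choice; an ortho OH traps C1' as a six-membered lactol, which is oxidised in the same step to a lactone (temporary ring C).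
3. Forward order: ring C (step 1); ring B by Mitsunobu etherification of the one OH that is not next to the chain, then Friedel–Crafts acylation (steps 4–5; either ortho carbon gives the same compound once ring C is opened to the methyl ester); C8, the last free ring carbon, takes ring D by iodination and Negishi coupling (steps 6, 11), then the prenyl group with dearomatisation (step 12); ester hydrolysis (step 13).
4. Stereochemistry: C3' from the amine catalyst (step 1); C2/C3 from an Evans syn-aldol and Mitsunobu inversion (steps 2–4); ring D from (1S)-(−)-verbenone, whose cyclobutane C1–C6–C5–C7 is kept intact after excision of C3 (steps 7–10); C8 from a chiral palladium catalyst (step 12).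

Key step: step 1

Assumption: commercial (1S)-(−)-verbenone is taken as enantiopure; if it is not, crystalline acid 15 is recrystallised to upgrade it.
Assumption: the sense of induction of the chiral diphosphine in step 12 cannot be predicted with confidence for this phenoxide; the (R,R)-ligand is written and its enantiomer is used if a pilot run shows the opposite face preference.

**Route**

Step 1
Reactants: 1 phloroglucinol; 2 (E)-oct-2-enal
Product: 4 (4S)-5,7-dihydroxy-4-pentyl-3,4-dihydro-2H-chromen-2-one, via lactol 3 (not isolated)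
Conditions: excess 1 (3 equiv), (R)-2-[diphenyl(trimethylsilyloxy)methyl]pyrrolidine (20 mol%), PhCO2H (20 mol%), MeCN, 0 °C to rt; aq. citric acid wash, solvent switch; [Cp*IrCl2]2 (2 mol%), K2CO3 (10 mol%), acetone, 40 °C
Reagents that add atoms: none
Why: The amine and 2 condense to the (E,E)-iminium ion, whose Re face at C3 is covered by the CPh2(OSiMe3) group of the (R)-catalyst, so a ring CH of 1, reacting as the enol-like carbon of its phenol/keto tautomer, adds to the Si face of C3 in a Friedel–Crafts-type conjugate addition, and this alone sets the (S) centre (the future C3'). Tautomerisation restores the arene, hydrolysis of the enamine returns the catalyst, and the adjacent phenol closes ring C by 6-exo-trig addition to the aldehyde carbon to give lactol 3. After the wash, which removes excess 1 and the amine, Oppenauer-type transfer dehydrogenation of the lactol C2–H to acetone at the iridium catalyst should give lactone 4 without an electrophilic oxidant that would attack the electron-rich ring A, and C4 is not involved. The closest known reaction type is the diarylprolinol-silyl-ether-catalysed Friedel–Crafts alkylation/hemiacetalisation of naphthols, sesamol and 3,5-dimethoxyphenol with enals, followed by oxidation of the lactol to the dihydrocoumarin. No regiochemistry has to be controlled because the three ring CH of 1 are homotopic and each has two ortho OH groups; the step needs mono-alkylation (excess 1), 1,4- instead of 1,2-addition (β-monosubstituted enal, bulky amine) and face selection (catalyst). The lactone holds C1' at the oxidation level of the acid and marks the oxygen para to the chain as the future O1.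

Step 2
Reactants: 5 (R)-4-benzyl-3-propanoyl-1,3-oxazolidin-2-one; 6 acetaldehyde
Product: 7 (R)-4-benzyl-3-[(2R,3S)-3-hydroxy-2-methylbutanoyl]-1,3-oxazolidin-2-one
Conditions: Bu2BOTf, iPr2NEt, CH2Cl2, 0 °C; 6, −78 to 0 °C; pH 7 buffer, MeOH, H2O2
Reagents that add atoms: none
Why: Evans aldol reaction: the Z-boron enolate of 5 adds to acetaldehyde through a Zimmerman–Traxler chair on the face away from the benzyl group, which sets the syn (2R,3S) pair.

Step 3
Reactants: 7 (R)-4-benzyl-3-[(2R,3S)-3-hydroxy-2-methylbutanoyl]-1,3-oxazolidin-2-one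
Product: 8 methyl (2R,3S)-3-hydroxy-2-methylbutanoate
Conditions: NaOMe (1.1 equiv), MeOH, 0 °C, 10 min; AcOH
Reagents that add atoms: methanol (as sodium methoxide), CO
Why: Transesterification: methoxide attacks the exocyclic imide carbonyl and releases the auxiliary, and the short exposure at 0 °C avoids retro-aldol cleavage and C2 epimerisation.

Step 4
Reactants: 4 (4S)-5,7-dihydroxy-4-pentyl-3,4-dihydro-2H-chromen-2-one; 8 methyl (2R,3S)-3-hydroxy-2-methylbutanoate
Product: 9 methyl (2R,3R)-3-{[(4S)-5-hydroxy-2-oxo-4-pentyl-3,4-dihydro-2H-chromen-7-yl]oxy}-2-methylbutanoate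
Conditions: 8 (1.05 equiv), PPh3, DIAD, THF, 0 °C to rt
Reagents that add atoms: none
Why: Mitsunobu etherification: the 7-OH of 4 (para to the chain-bearing carbon, the future O1) is the only hydroxyl not flanked by the branched C4 substituent (the 5-OH is peri to it, the third oxygen is in the lactone), so it displaces the activated secondary alcohol by SN2 with inversion, turning (3S) into the (3R) aryl ether (future C2), while the (2R) centre (future C3) is untouched.

Step 5
Reactants: 9 methyl (2R,3R)-3-{[(4S)-5-hydroxy-2-oxo-4-pentyl-3,4-dihydro-2H-chromen-7-yl]oxy}-2-methylbutanoate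
Product: 12 methyl (3S)-3-[(2R,3R)-5,7-dihydroxy-2,3-dimethyl-4-oxo-3,4-dihydro-2H-chromen-6-yl]octanoate, via diacid 10 (not isolated), via tricyclic lactone 11 (not isolated)
Conditions: LiOH, THF/H2O, 0 °C to rt, then HCl; P2O5 in MeSO3H (1:10 w/w), rt; MeOH, 40 °C
Reagents that add atoms: lithium hydroxide, [Li+].[OH-]; methanol, CO
Why: Saponification frees both acids, intramolecular Friedel–Crafts acylation then closes ring B onto either of the two equivalent carbons ortho to the ether oxygen (the ring oxygen is para to the chain, so both give the same constitution), the side-chain acid relactonises on the non-chelated OH, and acidic methanol opens this lactone to the methyl ester; no stereocentre is formed, and the trans-2,3-dimethyl arrangement is also the thermodynamic one.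

Step 6
Reactants: 12 methyl (3S)-3-[(2R,3R)-5,7-dihydroxy-2,3-dimethyl-4-oxo-3,4-dihydro-2H-chromen-6-yl]octanoate
Product: 13 methyl (3S)-3-[(2R,3R)-5,7-dihydroxy-8-iodo-2,3-dimethyl-4-oxo-3,4-dihydro-2H-chromen-6-yl]octanoate
Conditions: NIS (1.0 equiv), MeCN, 0 °C
Reagents that add atoms: N-iodosuccinimide, O=C1CCC(=O)N1I
Why: Electrophilic aromatic iodination at C8, the only unsubstituted carbon of the electron-rich ring A.

Step 7
Reactants: 14 (1S,5S)-4,6,6-trimethylbicyclo[3.1.1]hept-3-en-2-one ((1S)-(−)-verbenone)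
Product: 15 (1S,3R)-3-acetyl-2,2-dimethylcyclobutane-1-carboxylic acid
Conditions: RuCl3·xH2O (2 mol%), NaIO4 (4.1 equiv), CCl4/MeCN/H2O, rt
Reagents that add atoms: sodium periodate, [Na+].[O-]I(=O)(=O)=O
Why: RuO4-mediated oxidative cleavage of the enone C3=C4 bond and oxidative decarboxylation of the resulting α-keto acid excise C3 and leave the cis-1,3-disubstituted cyclobutane of the pinane skeleton with both stereocentres untouched.

Step 8
Reactants: 15 (1S,3R)-3-acetyl-2,2-dimethylcyclobutane-1-carboxylic acid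
Product: 16 (1S,3S)-2,2-dimethyl-3-(prop-1-en-2-yl)cyclobutane-1-carboxylic acid
Conditions: Ph3PCH3Br (2.5 equiv), KOtBu (2.4 equiv), THF, 0 °C to rt; aq. HCl
Reagents that add atoms: methyltriphenylphosphonium bromide, C[P+](c1ccccc1)(c1ccccc1)c1ccccc1.[Br-]
Why: Wittig methylenation of the ketone (the carboxylate is inert to the ylide) builds the isopropenyl group, and adding 15 to the preformed ylide at 0 °C limits epimerisation next to the ketone.

Step 9
Reactants: 16 (1S,3S)-2,2-dimethyl-3-(prop-1-en-2-yl)cyclobutane-1-carboxylic acid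
Product: 17 [(1S,3S)-2,2-dimethyl-3-(prop-1-en-2-yl)cyclobutyl]methanol
Conditions: LiAlH4, Et2O, 0 °C to rt; H2O
Reagents that add atoms: none
Why: Hydride reduction of the carboxylic acid to the primary alcohol, which does not touch the ring stereocentres or the alkene.

Step 10
Reactants: 17 [(1S,3S)-2,2-dimethyl-3-(prop-1-en-2-yl)cyclobutyl]methanol
Product: 18 (1S,3S)-1-(iodomethyl)-2,2-dimethyl-3-(prop-1-en-2-yl)cyclobutane
Conditions: I2, PPh3, imidazole, CH2Cl2, 0 °C to rt
Reagents that add atoms: iodine, II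
Why: Appel iodination, an SN2 displacement of the oxyphosphonium group at the primary carbon, avoids any cyclobutylcarbinyl cation and leaves the acid-sensitive isopropenyl group alone.

Step 11
Reactants: 18 (1S,3S)-1-(iodomethyl)-2,2-dimethyl-3-(prop-1-en-2-yl)cyclobutane; 13 methyl (3S)-3-[(2R,3R)-5,7-dihydroxy-8-iodo-2,3-dimethyl-4-oxo-3,4-dihydro-2H-chromen-6-yl]octanoate
Product: 20 methyl (3S)-3-[(2R,3R)-8-{[(1R,3S)-2,2-dimethyl-3-(prop-1-en-2-yl)cyclobutyl]methyl}-5,7-dihydroxy-2,3-dimethyl-4-oxo-3,4-dihydro-2H-chromen-6-yl]octanoate, via alkylzinc iodide 19 (not isolated)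
Conditions: Zn dust, LiCl, THF, 40 °C; then 13, Pd(OAc)2 (4 mol%), SPhos (8 mol%), THF, 25 °C, slow addition of 19 (2 equiv)
Reagents that add atoms: none
Why: Negishi coupling: zinc insertion into the primary C–I bond and sp2–sp3 coupling at zerovalent palladium tolerate the ester, the ketone and (with slow addition) the free phenols, and neither reacting carbon is a stereocentre.

Step 12
Reactants: 20 methyl (3S)-3-[(2R,3R)-8-{[(1R,3S)-2,2-dimethyl-3-(prop-1-en-2-yl)cyclobutyl]methyl}-5,7-dihydroxy-2,3-dimethyl-4-oxo-3,4-dihydro-2H-chromen-6-yl]octanoate; 21 3-methylbut-2-en-1-yl acetate (prenyl acetate)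
Product: 22 methyl (3S)-3-[(2R,3R,8R)-8-{[(1R,3S)-2,2-dimethyl-3-(prop-1-en-2-yl)cyclobutyl]methyl}-5-hydroxy-2,3-dimethyl-8-(3-methylbut-2-en-1-yl)-4,7-dioxo-3,4,7,8-tetrahydro-2H-chromen-6-yl]octanoate
Conditions: 21 (1.5 equiv), Pd2(dba)3·CHCl3 (2.5 mol%), (1R,2R)-N,N'-bis[2-(diphenylphosphanyl)benzoyl]cyclohexane-1,2-diamine (7.5 mol%), Cs2CO3 (1.2 equiv), CH2Cl2, 0 °C to rt
Reagents that add atoms: none
Why: Proposed new method: zerovalent palladium ionises 21 to a cationic π-prenyl complex held in the chiral pocket of the diphosphine; the cesium 7-phenoxide of 20 (the 5-OH stays chelated to C4=O) attacks the unsubstituted allyl terminus through C8, the only carbon ortho to O7 that does not carry a branched substituent, and since C8 is already substituted the adduct cannot rearomatise, so the quaternary centre is formed on the face chosen by the ligand, while O-prenyl ethers re-ionise under the catalyst and funnel to the C-alkylated vinylogous acid; the closest known reaction types are the palladium/chiral-diphosphine intermolecular allylic dearomatisation of 1-substituted 2-naphthols and the racemic palladium-catalysed dearomative prenylation of acylphloroglucinols.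

Step 13
Reactants: 22 methyl (3S)-3-[(2R,3R,8R)-8-{[(1R,3S)-2,2-dimethyl-3-(prop-1-en-2-yl)cyclobutyl]methyl}-5-hydroxy-2,3-dimethyl-8-(3-methylbut-2-en-1-yl)-4,7-dioxo-3,4,7,8-tetrahydro-2H-chromen-6-yl]octanoate
Product: 23 (3S)-3-[(2R,3R,8R)-8-{[(1R,3S)-2,2-dimethyl-3-(prop-1-en-2-yl)cyclobutyl]methyl}-5-hydroxy-2,3-dimethyl-8-(3-methylbut-2-en-1-yl)-4,7-dioxo-3,4,7,8-tetrahydro-2H-chromen-6-yl]octanoic acid (CNP0208815.1)
Conditions: LiOH, THF/MeOH/H2O, 0 °C to rt; 0.5 M HCl to pH 3, 0 °C
Reagents that add atoms: lithium hydroxide, [Li+].[OH-]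
Why: Saponification of the methyl ester; under base ring A is present as its vinylogous-acid enolate, which protects C3 from enolisation and ring B from retro-oxa-Michael opening, and the mild acidification spares the isopropenylcyclobutane.

**Compound list**

1 | phloroglucinol (benzene-1,3,5-triol) | Oc1cc(O)cc(O)c1 | starting material
2 | (E)-oct-2-enal | CCCCC/C=C/C=O | starting material
3 | (4S)-4-pentyl-3,4-dihydro-2H-chromene-2,5,7-triol (lactol as both C2 anomers; not isolated) | CCCCC[C@H]1CC(O)Oc2cc(O)cc(O)c21 | intermediate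
4 | (4S)-5,7-dihydroxy-4-pentyl-3,4-dihydro-2H-chromen-2-one | CCCCC[C@H]1CC(=O)Oc2cc(O)cc(O)c21 | intermediate
5 | (R)-4-benzyl-3-propanoyl-1,3-oxazolidin-2-one | CCC(=O)N1[C@H](Cc2ccccc2)COC1=O | starting material
6 | acetaldehyde | CC=O | starting material
7 | (R)-4-benzyl-3-[(2R,3S)-3-hydroxy-2-methylbutanoyl]-1,3-oxazolidin-2-one | C[C@H](O)[C@@H](C)C(=O)N1[C@H](Cc2ccccc2)COC1=O | intermediate
8 | methyl (2R,3S)-3-hydroxy-2-methylbutanoate | C[C@H](O)[C@@H](C)C(=O)OC | intermediate
9 | methyl (2R,3R)-3-{[(4S)-5-hydroxy-2-oxo-4-pentyl-3,4-dihydro-2H-chromen-7-yl]oxy}-2-methylbutanoate | CCCCC[C@H]1CC(=O)Oc2cc(O[C@H](C)[C@@H](C)C(=O)OC)cc(O)c21 | intermediate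
10 | (3S)-3-(4-{[(2R,3R)-3-carboxybutan-2-yl]oxy}-2,6-dihydroxyphenyl)octanoic acid (not isolated) | CCCCC[C@@H](CC(=O)O)c1c(O)cc(O[C@H](C)[C@@H](C)C(=O)O)cc1O | intermediate
11 | (2R,3R,6S)-5-hydroxy-2,3-dimethyl-6-pentyl-2,3,6,7-tetrahydropyrano[3,2-g]chromene-4,8-dione (not isolated) | CCCCC[C@H]1CC(=O)Oc2cc3O[C@H](C)[C@@H](C)C(=O)c3c(O)c21 | intermediate
12 | methyl (3S)-3-[(2R,3R)-5,7-dihydroxy-2,3-dimethyl-4-oxo-3,4-dihydro-2H-chromen-6-yl]octanoate | CCCCC[C@@H](CC(=O)OC)c1c(O)cc2O[C@H](C)[C@@H](C)C(=O)c2c1O | intermediate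
13 | methyl (3S)-3-[(2R,3R)-5,7-dihydroxy-8-iodo-2,3-dimethyl-4-oxo-3,4-dihydro-2H-chromen-6-yl]octanoate | CCCCC[C@@H](CC(=O)OC)c1c(O)c(I)c2O[C@H](C)[C@@H](C)C(=O)c2c1O | intermediate
14 | (1S,5S)-4,6,6-trimethylbicyclo[3.1.1]hept-3-en-2-one ((1S)-(−)-verbenone) | CC1=CC(=O)[C@H]2C[C@@H]1C2(C)C | starting material
15 | (1S,3R)-3-acetyl-2,2-dimethylcyclobutane-1-carboxylic acid | CC(=O)[C@@H]1C[C@H](C(=O)O)C1(C)C | intermediate
16 | (1S,3S)-2,2-dimethyl-3-(prop-1-en-2-yl)cyclobutane-1-carboxylic acid | C=C(C)[C@@H]1C[C@H](C(=O)O)C1(C)C | intermediate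
17 | [(1S,3S)-2,2-dimethyl-3-(prop-1-en-2-yl)cyclobutyl]methanol | C=C(C)[C@@H]1C[C@H](CO)C1(C)C | intermediate
18 | (1S,3S)-1-(iodomethyl)-2,2-dimethyl-3-(prop-1-en-2-yl)cyclobutane | C=C(C)[C@@H]1C[C@H](CI)C1(C)C | intermediate
19 | {[(1S,3S)-2,2-dimethyl-3-(prop-1-en-2-yl)cyclobutyl]methyl}zinc iodide (not isolated) | C=C(C)[C@@H]1C[C@H](C[Zn]I)C1(C)C | intermediate
20 | methyl (3S)-3-[(2R,3R)-8-{[(1R,3S)-2,2-dimethyl-3-(prop-1-en-2-yl)cyclobutyl]methyl}-5,7-dihydroxy-2,3-dimethyl-4-oxo-3,4-dihydro-2H-chromen-6-yl]octanoate | CCCCC[C@@H](CC(=O)OC)c1c(O)c(C[C@H]3C[C@@H](C(C)=C)C3(C)C)c2O[C@H](C)[C@@H](C)C(=O)c2c1O | intermediate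
21 | 3-methylbut-2-en-1-yl acetate (prenyl acetate) | CC(C)=CCOC(C)=O | starting material
22 | methyl (3S)-3-[(2R,3R,8R)-8-{[(1R,3S)-2,2-dimethyl-3-(prop-1-en-2-yl)cyclobutyl]methyl}-5-hydroxy-2,3-dimethyl-8-(3-methylbut-2-en-1-yl)-4,7-dioxo-3,4,7,8-tetrahydro-2H-chromen-6-yl]octanoate | C=C(C)[C@@H]1C[C@H](C[C@@]2(CC=C(C)C)C(=O)C([C@@H](CCCCC)CC(=O)OC)=C(O)C3=C2O[C@H](C)[C@@H](C)C3=O)C1(C)C | intermediate
23 | (3S)-3-[(2R,3R,8R)-8-{[(1R,3S)-2,2-dimethyl-3-(prop-1-en-2-yl)cyclobutyl]methyl}-5-hydroxy-2,3-dimethyl-8-(3-methylbut-2-en-1-yl)-4,7-dioxo-3,4,7,8-tetrahydro-2H-chromen-6-yl]octanoic acid | C=C(C)[C@@H]1C[C@H](C[C@@]2(CC=C(C)C)C(=O)C([C@@H](CCCCC)CC(=O)O)=C(O)C3=C2O[C@H](C)[C@@H](C)C3=O)C1(C)C | target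

**Count and risks**

Total step count: 13. Longest linear sequence: 8 steps (2, 3, 4, 5, 6, 11, 12, 13 from oxazolidinone 5; the sequences from phloroglucinol, steps 1, 4, 5, 6, 11, 12, 13, and from verbenone, steps 7 to 13, have 7 steps each).

Three steps most likely to fail:

1. Step 12 (bears the label "Proposed new method:"). What may go wrong: poor or reversed facial selectivity at C8, because the two faces of the ring A phenoxide differ only through remote groups, and O-prenylation that does not funnel to carbon. Fallback (known chemistry): setting out from 20, base-mediated alkylative dearomatisation of the acylphloroglucinol (prenyl bromide, NaOMe, MeOH, −20 to 0 °C, the classical C-prenylation that leads to lupulone-type triketones) should give 22 together with its C8 epimer, methyl (3S)-3-[(2R,3R,8S)-8-{[(1R,3S)-2,2-dimethyl-3-(prop-1-en-2-yl)cyclobutyl]methyl}-5-hydroxy-2,3-dimethyl-8-(3-methylbut-2-en-1-yl)-4,7-dioxo-3,4,7,8-tetrahydro-2H-chromen-6-yl]octanoate F1. The two diastereomers are separated by preparative HPLC and the route is rejoined at 22.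

2. Step 11. What may go wrong: ring opening of the cyclobutylcarbinyl radical during zinc insertion, protonolysis of the carbon–zinc bond by the two phenols, or protodeiodination of the electron-rich, doubly ortho-substituted iodide. Fallback: setting out from 18 and 13, lithium–iodine exchange (t-BuLi, Et2O, −78 °C, a polar exchange without free radicals) gives {[(1S,3S)-2,2-dimethyl-3-(prop-1-en-2-yl)cyclobutyl]methyl}lithium F2, which is trapped with 9-methoxy-9-BBN as lithium 9-{[(1S,3S)-2,2-dimethyl-3-(prop-1-en-2-yl)cyclobutyl]methyl}-9-methoxy-9-boranuidabicyclo[3.3.1]nonane F3. B-alkyl Suzuki–Miyaura coupling of this borinate with 13 (Pd(dppf)Cl2, aq. K3PO4, DMF, rt), in which the phenoxides are spectators and transmetalation goes through boron instead of zinc, rejoins the route at 20.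

3. Step 4. What may go wrong: dehydration of the β-hydroxy ester to methyl tiglate under the redox conditions, and incomplete discrimination between the 7-OH and the 5-OH of 4. Fallback: setting out from 7 and 4, LiOH/H2O2 cleavage of 7 gives (2R,3S)-3-hydroxy-2-methylbutanoic acid F4, and PhSO2Cl in pyridine closes it by carboxyl activation (retention) to (3R,4S)-3,4-dimethyloxetan-2-one F5. The 7-phenoxide of 4 (K2CO3, MeCN) opens this β-lactone by SN2 at C4 (alkyl–oxygen cleavage, inversion) to (2R,3R)-3-{[(4S)-5-hydroxy-2-oxo-4-pentyl-3,4-dihydro-2H-chromen-7-yl]oxy}-2-methylbutanoic acid F6. P2O5 in MeSO3H and then MeOH, as in step 5 but without the saponification, take this acid to 12; acylation at either carbon ortho to the ether oxygen converges on 12 after methanolysis of the lactone.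

Further compounds
F1 | step 12 | methyl (3S)-3-[(2R,3R,8S)-8-{[(1R,3S)-2,2-dimethyl-3-(prop-1-en-2-yl)cyclobutyl]methyl}-5-hydroxy-2,3-dimethyl-8-(3-methylbut-2-en-1-yl)-4,7-dioxo-3,4,7,8-tetrahydro-2H-chromen-6-yl]octanoate (C8 epimer of 22) | C=C(C)[C@@H]1C[C@H](C[C@]2(CC=C(C)C)C(=O)C([C@@H](CCCCC)CC(=O)OC)=C(O)C3=C2O[C@H](C)[C@@H](C)C3=O)C1(C)C
F2 | step 11 | {[(1S,3S)-2,2-dimethyl-3-(prop-1-en-2-yl)cyclobutyl]methyl}lithium | [Li]C[C@H]1C[C@@H](C(C)=C)C1(C)C
F3 | step 11 | lithium 9-{[(1S,3S)-2,2-dimethyl-3-(prop-1-en-2-yl)cyclobutyl]methyl}-9-methoxy-9-boranuidabicyclo[3.3.1]nonane | [Li+].CO[B-]1(C[C@H]2C[C@@H](C(C)=C)C2(C)C)C2CCCC1CCC2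
F4 | step 4 | (2R,3S)-3-hydroxy-2-methylbutanoic acid | C[C@H](O)[C@@H](C)C(=O)O
F5 | step 4 | (3R,4S)-3,4-dimethyloxetan-2-one | C[C@@H]1OC(=O)[C@@H]1C
F6 | step 4 | (2R,3R)-3-{[(4S)-5-hydroxy-2-oxo-4-pentyl-3,4-dihydro-2H-chromen-7-yl]oxy}-2-methylbutanoic acid | CCCCC[C@H]1CC(=O)Oc2cc(O[C@H](C)[C@@H](C)C(=O)O)cc(O)c21
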